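C6–C1'' (prenyl, ring A) and C3'–C1''' (geranyl, ring B) are cut in one operation, after O7 is re-silylated. Each chain goes back to the phenol oxygen beside it, O5 or O4'.
Enabling feature: of the two carbons ortho to O5 only C6 bears hydrogen (the other is the fusion atom C4a). On ring B, C3' and C5' ortho to O4' are equivalent and the para carbon C1' holds C3, so the site of each ether decides where its chain lands.
The bis-ether goes back to the flat isoflavone and then to genistein, which supplies rings A, B and C ready-made. No ring is formed in the route.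
Forward order: O7 silylation, O4' geranylation, O5 prenylation (reactivity 7-OH > 4'-OH > chelated 5-OH), reduction and reoxidation of ring C, twofold O-to-C shift, desilylation.
Stereochemistry: C3 (R) comes from catalyst control in an asymmetric transfer hydrogenation with dynamic kinetic resolution, which gives the cis-(3R,4R)-isoflavan-4-ol. C4 is then erased by oxidation, and the E alkene comes with geraniol.

Key step: step 6

Remark: isoflavonoid numbering is used (ring C O1–C4, ring A C5–C8, ring B primed, prenyl doubly primed, geranyl triply primed); the (R,R)-catalyst is chosen by analogy with aryl ketones and 4-chromanones, which it reduces to the (R)-benzylic alcohols, and the ring A ether is assumed to migrate before the ring B ether.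

Step 1
Reactants: 1 genistein
Product: 2 7-O-triisopropylsilylgenistein
Conditions: TIPSCl (1.05 equiv), imidazole, DMF, 0 °C
Reagents that add atoms: triisopropylsilyl chloride, CC(C)[Si](Cl)(C(C)C)C(C)C
Why: Chemoselective O-silylation of a polyphenol: 7-OH is a vinylogous carboxylic acid conjugated to C4=O and the only hydroxyl that imidazole ionises to a useful extent, 4'-OH is an ordinary phenol and 5-OH is locked in a hydrogen bond to C4=O, so one equivalent of the bulky chloride in the cold should cap O7 alone.

Step 2
Reactants: 2 7-O-triisopropylsilylgenistein; 3 geraniol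
Product: 4 4'-O-geranyl-7-O-triisopropylsilylgenistein
Conditions: PPh3, DIAD, THF, 0 °C → rt
Reagents that add atoms: none
Why: Mitsunobu etherification: the neutral medium spares the base-labile vinylogous silyl ester at O7, the free 4'-phenol displaces the oxyphosphonium group at the primary carbon C1 of geraniol in an SN2 sense so that the E alkene is untouched, and the chelated 5-OH is too slow to compete for a single equivalent of alcohol.

Step 3
Reactants: 4 4'-O-geranyl-7-O-triisopropylsilylgenistein; 5 prenol
Product: 6 4'-O-geranyl-5-O-prenyl-7-O-triisopropylsilylgenistein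
Conditions: PPh3, DIAD, THF, 0 °C → rt
Reagents that add atoms: none
Why: Mitsunobu etherification again, the established way to alkylate the hydrogen-bonded 5-OH of flavonoids and isoflavones by prenol without carbonate bases or heat, so the silyl ether and the geranyl ether stay in place and only O-alkylation is expected.

Step 4
Reactants: 6 4'-O-geranyl-5-O-prenyl-7-O-triisopropylsilylgenistein
Product: 8 (3R,4R)-cis-4'-geranyloxy-5-prenyloxy-7-(triisopropylsilyloxy)isoflavan-4-ol, via racemic isoflavanone 7 (not isolated)
Conditions: RuCl(p-cymene)[(R,R)-TsDPEN] (5 mol %), HCO2H, Et3N (amine in excess), EtOAc, 40 °C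
Reagents that add atoms: none
Why: Noyori–Ikariya asymmetric transfer hydrogenation run as a domino process with dynamic kinetic resolution, known for isoflavones: the ruthenium hydride first reduces the C2=C3 bond of the chromone to 7, triethylamine racemises C3 of 7 through the enol much faster than the ketone is reduced, and the (R,R)-catalyst then reduces only the (3R)-ketone by delivering hydride to the carbonyl face opposite the C3 aryl group, which sets C4 as R by catalyst control and C3 as R through the cis relationship, while trisubstituted alkenes, allyl aryl ethers and the silyl ether are left alone.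

Step 5
Reactants: 8 (3R,4R)-cis-4'-geranyloxy-5-prenyloxy-7-(triisopropylsilyloxy)isoflavan-4-ol
Product: 9 (R)-4'-O-geranyl-5-O-prenyl-7-O-triisopropylsilyl-2,3-dihydrogenistein
Conditions: Dess–Martin periodinane, NaHCO3, CH2Cl2, 0 °C
Reagents that add atoms: none
Why: Dess–Martin oxidation, the established non-racemising return from cis-isoflavan-4-ols to isoflavanones: the benzylic alcohol is oxidised in the cold in a bicarbonate-buffered aprotic medium that neither ionises the electron-rich benzylic alcohol nor enolises the product, so the relay centre C4 is erased and C3 keeps its R configuration.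

Step 6
Reactants: 9 (R)-4'-O-geranyl-5-O-prenyl-7-O-triisopropylsilyl-2,3-dihydrogenistein
Product: 11 (R)-3'-C-geranyl-6-C-prenyl-7-O-triisopropylsilyl-2,3-dihydrogenistein, via mono-shifted 6-C-prenyl 4'-O-geranyl ether 10 (not isolated)
Conditions: montmorillonite K10 (acid-activated clay, idealised Al2Si4O10(OH)2·nH2O, dried at 120 °C), CH2Cl2 (ca. 0.01 M), 0 °C → rt, filtered as soon as 10 is consumed
Reagents that add atoms: none
Why: Acid sites of the clay bind each ether oxygen (O5 in a chelate with the C4 carbonyl), the allylic C–O bond ionises to a surface-held contact pair of phenoxide and 3,3-disubstituted allyl cation, the pair collapses through the unhindered primary terminus of the cation onto the adjacent ortho carbon, and proton loss from the cyclohexadienone so formed restores the phenol; the chelated, better leaving ring A phenoxide should depart first (10) and the ring B ether should follow. The closest known reaction type is the clay-catalysed formal [1,3] O-to-C rearrangement of aryl prenyl ethers, established for prenyl phenyl ether, for 5-O-prenyl flavonoids (which give the 6-C-prenyl isomers) and for geranyl ethers of ortho-acylphenols; here it is run at two sites of one molecule. No ring closes and no stereocentre is created, the only new skeletal bonds being C6–C1'' and C3'–C1'''. The step needs ortho delivery on both rings, attack through the primary allyl terminus with the E geometry kept, no exchange of the chains between the rings, no chroman closure and no enolisation at C3. Ortho delivery is built into the substrate, since the second position ortho to O5 is the quaternary C4a and C8 lies far from the ion pair, while on ring B the para position is blocked by C3 and the two ortho positions are equivalent; high dilution and a collapse faster than rotation about the C2'''–C3''' bond of the cation guard against crossover and E/Z loss. After the shift 5-OH is tied to C4=O by a hydrogen bond and O7 is silylated, so only 4'-OH could add to a side chain, and dry clay, low temperature and prompt filtration hold back that closure as well as the slow acid-catalysed enolisation of the aryl ketone.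

Step 7
Reactants: 11 (R)-3'-C-geranyl-6-C-prenyl-7-O-triisopropylsilyl-2,3-dihydrogenistein
Product: 12 (R)-3'-geranyl-6-prenyl-2,3-dihydrogenistein (CNP0165005.1)
Conditions: TBAF, AcOH (1:1), THF, 0 °C
Reagents that add atoms: none
Why: Fluoride-induced cleavage of an aryl silyl ether: the 7-oxide para to the C4 carbonyl is an excellent leaving group from silicon so the reaction should be fast in the cold, and the acetic acid buffer protonates it at once, which keeps the medium too weakly basic to enolise the ketone and so preserves C3, the alkenes and the free phenols.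

Compound list
1 | genistein (5,7,4'-trihydroxyisoflavone) | O=c1c(-c2ccc(O)cc2)coc2cc(O)cc(O)c12 | starting material
2 | 7-O-triisopropylsilylgenistein | O=c1c(-c2ccc(O)cc2)coc2cc(O[Si](C(C)C)(C(C)C)C(C)C)cc(O)c12 | intermediate
3 | geraniol, (2E)-3,7-dimethylocta-2,6-dien-1-ol | CC(C)=CCC/C(C)=C/CO | starting material
4 | 4'-O-geranyl-7-O-triisopropylsilylgenistein | CC(C)=CCC/C(C)=C/COc1ccc(-c2coc3cc(O[Si](C(C)C)(C(C)C)C(C)C)cc(O)c3c2=O)cc1 | intermediate
5 | prenol, 3-methylbut-2-en-1-ol | CC(C)=CCO | starting material
6 | 4'-O-geranyl-5-O-prenyl-7-O-triisopropylsilylgenistein | CC(C)=CCC/C(C)=C/COc1ccc(-c2coc3cc(O[Si](C(C)C)(C(C)C)C(C)C)cc(OCC=C(C)C)c3c2=O)cc1 | intermediate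
7 | racemic 4'-O-geranyl-5-O-prenyl-7-O-triisopropylsilyl-2,3-dihydrogenistein (not isolated) | CC(C)=CCC/C(C)=C/COc1ccc(C2COc3cc(O[Si](C(C)C)(C(C)C)C(C)C)cc(OCC=C(C)C)c3C2=O)cc1 | intermediate
8 | (3R,4R)-cis-4'-geranyloxy-5-prenyloxy-7-(triisopropylsilyloxy)isoflavan-4-ol | CC(C)=CCC/C(C)=C/COc1ccc([C@@H]2COc3cc(O[Si](C(C)C)(C(C)C)C(C)C)cc(OCC=C(C)C)c3[C@@H]2O)cc1 | intermediate
9 | (R)-4'-O-geranyl-5-O-prenyl-7-O-triisopropylsilyl-2,3-dihydrogenistein | CC(C)=CCC/C(C)=C/COc1ccc([C@@H]2COc3cc(O[Si](C(C)C)(C(C)C)C(C)C)cc(OCC=C(C)C)c3C2=O)cc1 | intermediate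
10 | (R)-4'-O-geranyl-6-C-prenyl-7-O-triisopropylsilyl-2,3-dihydrogenistein (not isolated) | CC(C)=CCC/C(C)=C/COc1ccc([C@@H]2COc3cc(O[Si](C(C)C)(C(C)C)C(C)C)c(CC=C(C)C)c(O)c3C2=O)cc1 | intermediate
11 | (R)-3'-C-geranyl-6-C-prenyl-7-O-triisopropylsilyl-2,3-dihydrogenistein | CC(C)=CCC/C(C)=C/Cc1cc([C@@H]2COc3cc(O[Si](C(C)C)(C(C)C)C(C)C)c(CC=C(C)C)c(O)c3C2=O)ccc1O | intermediate
12 | (3R)-5,7-dihydroxy-3-(3-geranyl-4-hydroxyphenyl)-6-prenylchroman-4-one | CC(C)=CCC/C(C)=C/Cc1cc([C@@H]2COc3cc(O)c(CC=C(C)C)c(O)c3C2=O)ccc1O | target

Total step count: 7. Longest linear sequence: 7 steps (1 → 12).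

Steps most likely to fail

Risk 1, step 6. Several things may go wrong.
- The allyl cations may leak out of their ion pairs, which would exchange prenyl and geranyl between the rings, send prenyl to C8, or start cation–olefin cyclisation of the geranyl chain.
- The freed 4'-OH may close onto the new chain under acid.
- C3 may slowly enolise during the longer exposure that the less activated ring B ether needs.

The fallback uncouples the two migrations and moves the slow one ahead of the stereocentre, so that only one migrating group is present at a time. It sets out from 4. Montmorillonite K10 in CH2Cl2 at rt shifts the geranyl group on the achiral isoflavone and should give 3'-C-geranyl-7-O-triisopropylsilylgenistein F1. TIPSCl and imidazole in DMF cap the freed phenol to give 3'-C-geranyl-4',7-bis-O-triisopropylsilylgenistein F2. A Mitsunobu reaction with 5 gives its 5-O-prenyl ether F3. Transfer hydrogenation as in step 4 passes through the racemic isoflavanone F4 to the (3R,4R)-cis-isoflavan-4-ol F5, and buffered Dess–Martin oxidation gives the (R)-isoflavanone F6. A short, cold exposure to K10 then carries out only the directly precedented shift from O5 to C6. The ring B phenol is now silylated and cannot close a chroman, and the product is the 4',7-bis-O-triisopropylsilyl ether of the target F7. TBAF/AcOH removes both silyl groups, and the route is rejoined at 12.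

Risk 2, step 4. The ketone of 7 is flanked by the 5-O-prenyl group and is strongly donor-substituted. The second hydride transfer may stall at the racemic ketone, or may proceed with eroded cis and facial selectivity. The fallback replaces asymmetric catalysis by resolution with recycling, and it sets out from 6. Conjugate reduction by LiBH(s-Bu)3 in THF at −78 °C with an AcOH quench gives 7, now isolated. Preparative supercritical-fluid chromatography on an amylose tris(3,5-dimethylphenylcarbamate) phase separates 9 from its mirror image, (S)-4'-O-geranyl-5-O-prenyl-7-O-triisopropylsilyl-2,3-dihydrogenistein F8. F8 is racemised back to 7 by Et3N in CH2Cl2 and injected again. The route is rejoined at 9, and steps 4 and 5 fall away.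

Risk 3, step 1. Silylation may run on to O4', or the silyl group may scramble between O7 and O4', which would spoil the ordering of the three hydroxyls on which all later regiochemistry rests. The fallback reverses the order and relies on nucleophilicity instead of acidity, and it sets out from 1. KOt-Bu (2 equiv) in DMF forms the 7,4'-dianion, in which the localised 4'-phenoxide is the better nucleophile. One equivalent of geranyl bromide followed by an AcOH quench should give 4'-O-geranylgenistein F9. TIPSCl and imidazole then find only one reactive hydroxyl, 7-OH, and the route is rejoined at 4.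

Further compounds
F1 | step 6 | 3'-C-geranyl-7-O-triisopropylsilylgenistein | CC(C)=CCC/C(C)=C/Cc1cc(-c2coc3cc(O[Si](C(C)C)(C(C)C)C(C)C)cc(O)c3c2=O)ccc1O
F2 | step 6 | 3'-C-geranyl-4',7-bis-O-triisopropylsilylgenistein | CC(C)=CCC/C(C)=C/Cc1cc(-c2coc3cc(O[Si](C(C)C)(C(C)C)C(C)C)cc(O)c3c2=O)ccc1O[Si](C(C)C)(C(C)C)C(C)C
F3 | step 6 | 3'-C-geranyl-5-O-prenyl-4',7-bis-O-triisopropylsilylgenistein | CC(C)=CCC/C(C)=C/Cc1cc(-c2coc3cc(O[Si](C(C)C)(C(C)C)C(C)C)cc(OCC=C(C)C)c3c2=O)ccc1O[Si](C(C)C)(C(C)C)C(C)C
F4 | step 6 | racemic 3'-C-geranyl-5-O-prenyl-4',7-bis-O-triisopropylsilyl-2,3-dihydrogenistein | CC(C)=CCC/C(C)=C/Cc1cc(C2COc3cc(O[Si](C(C)C)(C(C)C)C(C)C)cc(OCC=C(C)C)c3C2=O)ccc1O[Si](C(C)C)(C(C)C)C(C)C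
F5 | step 6 | (3R,4R)-cis-3'-geranyl-5-prenyloxy-4',7-bis(triisopropylsilyloxy)isoflavan-4-ol | CC(C)=CCC/C(C)=C/Cc1cc([C@@H]2COc3cc(O[Si](C(C)C)(C(C)C)C(C)C)cc(OCC=C(C)C)c3[C@@H]2O)ccc1O[Si](C(C)C)(C(C)C)C(C)C
F6 | step 6 | (R)-3'-C-geranyl-5-O-prenyl-4',7-bis-O-triisopropylsilyl-2,3-dihydrogenistein | CC(C)=CCC/C(C)=C/Cc1cc([C@@H]2COc3cc(O[Si](C(C)C)(C(C)C)C(C)C)cc(OCC=C(C)C)c3C2=O)ccc1O[Si](C(C)C)(C(C)C)C(C)C
F7 | step 6 | (R)-3'-C-geranyl-6-C-prenyl-4',7-bis-O-triisopropylsilyl-2,3-dihydrogenistein | CC(C)=CCC/C(C)=C/Cc1cc([C@@H]2COc3cc(O[Si](C(C)C)(C(C)C)C(C)C)c(CC=C(C)C)c(O)c3C2=O)ccc1O[Si](C(C)C)(C(C)C)C(C)C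
F8 | step 4 | (S)-4'-O-geranyl-5-O-prenyl-7-O-triisopropylsilyl-2,3-dihydrogenistein | CC(C)=CCC/C(C)=C/COc1ccc([C@H]2COc3cc(O[Si](C(C)C)(C(C)C)C(C)C)cc(OCC=C(C)C)c3C2=O)cc1
F9 | step 1 | 4'-O-geranylgenistein | CC(C)=CCC/C(C)=C/COc1ccc(-c2coc3cc(O)cc(O)c3c2=O)cc1
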